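**Retrosynthetic overview**
1. Last bond: the aryl allyl ether C–O bond, from the 5-OH of phthalide 4 and chain alcohol 10 (Mitsunobu).
2. Key C–C bond: C3a–C3 of the phthalide, from aryl bromide 2 and a hydroxymethyl anion equivalent (Bu3SnCH2OH). This joins a formaldehyde-level carbon of inverted polarity to an aryl halide carbon, two carbons that are both normally electrophilic. The lactone closes in the same flask.
3. Bromide 2 comes from methyl 3-O-methylgallate 1 by bromination ortho to the free 3-OH.
4. Chain alcohol 10 comes from (2E,6E)-farnesol 5 by terminal Markovnikov hydration, bis-acetylation and selective removal of the primary acetate.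
5. Ring order: ring A (benzene) is bought; ring B (the γ-lactone) is the only ring formed, in step 2.

Assumption: the target has no stereocentre, so "single enantiomer" is read as the single (2E,6E) geometric isomer; both alkene geometries are bought with (2E,6E)-farnesol and never touched.

**Step 1**
Reactants: 1 methyl 3,4-dihydroxy-5-methoxybenzoate
Product: 2 methyl 2-bromo-3,4-dihydroxy-5-methoxybenzoate
Conditions: NBS (1.0 equiv), iPr2NH (10 mol%), CH2Cl2, 0 °C to rt
Reagents that add atoms: N-bromosuccinimide, O=C1CCC(=O)N1Br
Why: Amine-mediated ortho-selective electrophilic aromatic bromination, in which the N-bromoamine is delivered through a hydrogen bond to the phenol and C2 is the only free position ortho to a hydroxyl (it is also para to the methoxy group), in line with the 2-bromination of isovanillin-type 3-hydroxy-4-alkoxy aryl carbonyl compounds.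

**Step 2**
Reactants: 2 methyl 2-bromo-3,4-dihydroxy-5-methoxybenzoate
Product: 4 4,5-dihydroxy-6-methoxyisobenzofuran-1(3H)-one, via hydroxymethyl benzoate 3 (not isolated)
Conditions: Bu3SnCH2OH (1.5 equiv), Pd2(dba)3 (5 mol%), XPhos (12 mol%), 1,4-dioxane, 100 °C, Ar; then TsOH·H2O (10 mol%), rt
Reagents that add atoms: (tributylstannyl)methanol, CCCC[Sn](CCCC)(CCCC)CO
Why: Migita–Kosugi–Stille cross-coupling in which zerovalent palladium inserts into the C–Br bond (helped by the ortho ester) and the stannane transfers CH2OH as a hydroxymethyl anion equivalent, after which the new benzylic alcohol lactonizes onto the neighbouring methyl ester (5-exo-trig, loss of methanol), the known route from 2-bromobenzoates to phthalides, applied here to an unprotected catechol.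

**Step 3**
Reactants: 5 (2E,6E)-farnesol
Product: 7 (2E,6E)-3,7,11-trimethyldodeca-2,6-diene-1,11-diol, via alkylmercury acetate 6 (not isolated)
Conditions: Hg(OAc)2 (1.0 equiv), THF/H2O (1:1), 0 °C to rt; then 3 M NaOH, NaBH4, 0 °C
Reagents that add atoms: water, O
Why: Markovnikov oxymercuration–demercuration with one equivalent of Hg(OAc)2 takes the terminal isopropylidene alkene, the most accessible one (the 2,3-alkene is deactivated by the allylic oxygen, the 6,7-alkene is flanked on both sides), and the transient C10–Hg stereocentre is erased on reduction, so both E alkenes are unchanged.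

**Step 4**
Reactants: 7 (2E,6E)-3,7,11-trimethyldodeca-2,6-diene-1,11-diol
Product: 9 (2E,6E)-3,7,11-trimethyldodeca-2,6-diene-1,11-diyl diacetate, via primary monoacetate 8 (not isolated)
Conditions: Ac2O (5 equiv), Et3N (6 equiv), DMAP (0.5 equiv), CH2Cl2, rt, 36 h
Reagents that add atoms: acetic anhydride, CC(=O)OC(C)=O
Why: DMAP-catalysed (Steglich-type) acylation through the N-acetylpyridinium ion acetylates the primary alcohol at once and the hindered tertiary alcohol on prolonged reaction, under basic conditions that cannot ionize or eliminate the tertiary centre.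

**Step 5**
Reactants: 9 (2E,6E)-3,7,11-trimethyldodeca-2,6-diene-1,11-diyl diacetate
Product: 10 (2E,6E)-11-acetoxy-3,7,11-trimethyldodeca-2,6-dien-1-ol
Conditions: K2CO3 (0.3 equiv), MeOH, 0 °C, 1–2 h (TLC control)
Reagents that add atoms: none
Why: Zemplén-type base-catalysed transesterification removes the unhindered primary allylic acetate far faster than the hindered tertiary acetate, so stopping at low temperature leaves the tertiary ester in place.

**Step 6**
Reactants: 4 4,5-dihydroxy-6-methoxyisobenzofuran-1(3H)-one; 10 (2E,6E)-11-acetoxy-3,7,11-trimethyldodeca-2,6-dien-1-ol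
Product: 11 Farnesylemefuranone F
Conditions: PPh3 (1.2 equiv), DIAD (1.2 equiv), THF, 0 °C to rt
Reagents that add atoms: none
Why: Mitsunobu etherification in which the betaine deprotonates the more acidic 5-OH (para to the lactone carbonyl, the same bias that gives 4-O-alkylation of 5-hydroxyvanillin and gallates) and that phenoxide displaces the primary allylic oxyphosphonium by SN2, with no acid or metal present that could scramble the two E alkenes.

**Compound list**
1 | methyl 3,4-dihydroxy-5-methoxybenzoate (methyl 3-O-methylgallate) | COC(=O)c1cc(O)c(O)c(OC)c1 | starting material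
2 | methyl 2-bromo-3,4-dihydroxy-5-methoxybenzoate | COC(=O)c1cc(OC)c(O)c(O)c1Br | intermediate
3 | methyl 3,4-dihydroxy-2-(hydroxymethyl)-5-methoxybenzoate (formed in the flask) | COC(=O)c1cc(OC)c(O)c(O)c1CO | intermediate
4 | 4,5-dihydroxy-6-methoxyisobenzofuran-1(3H)-one | COc1cc2c(c(O)c1O)COC2=O | intermediate
5 | (2E,6E)-3,7,11-trimethyldodeca-2,6,10-trien-1-ol ((2E,6E)-farnesol) | OC/C=C(\C)CC/C=C(\C)CCC=C(C)C | starting material
6 | (2E,6E)-10-(acetoxymercurio)-3,7,11-trimethyldodeca-2,6-diene-1,11-diol (racemic at C10, formed in the flask) | OC/C=C(\C)CC/C=C(\C)CCC([Hg]OC(C)=O)C(C)(C)O | intermediate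
7 | (2E,6E)-3,7,11-trimethyldodeca-2,6-diene-1,11-diol | OC/C=C(\C)CC/C=C(\C)CCCC(C)(C)O | intermediate
8 | (2E,6E)-11-hydroxy-3,7,11-trimethyldodeca-2,6-dien-1-yl acetate (formed in the flask) | CC(=O)OC/C=C(\C)CC/C=C(\C)CCCC(C)(C)O | intermediate
9 | (2E,6E)-3,7,11-trimethyldodeca-2,6-diene-1,11-diyl diacetate | CC(=O)OC/C=C(\C)CC/C=C(\C)CCCC(C)(C)OC(C)=O | intermediate
10 | (2E,6E)-11-acetoxy-3,7,11-trimethyldodeca-2,6-dien-1-ol | OC/C=C(\C)CC/C=C(\C)CCCC(C)(C)OC(C)=O | intermediate
11 | Farnesylemefuranone F, (6E,10E)-12-[(4-hydroxy-6-methoxy-1-oxo-1,3-dihydroisobenzofuran-5-yl)oxy]-2,6,10-trimethyldodeca-6,10-dien-2-yl acetate | COc1cc2c(c(O)c1OC/C=C(\C)CC/C=C(\C)CCCC(C)(C)OC(C)=O)COC2=O | target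

**Step count**
Total steps: 6. Longest linear sequence: 4 (steps 3, 4, 5, 6 from farnesol); the aromatic branch is 3 (steps 1, 2, 6).

**Three steps most likely to fail**

Step 1 (regiochemistry of bromination, C2 against C6, and possible oxidation of the catechol by NBS). The fallback sets out from compound 1 and comes back at compound 2, placing the bromine by deprotonation instead of electrophilic substitution. Compound 1 is converted with 2,2-dimethoxypropane and catalytic TsOH (toluene, reflux) into methyl 7-methoxy-2,2-dimethyl-1,3-benzodioxole-5-carboxylate F1. Directed ortho-magnesiation with TMPMgCl·LiCl (THF, −20 °C) takes the C–H flanked by the ester and the dioxole oxygen; the other ortho C–H is shielded by the methoxy methyl group, which is turned toward it. Quenching with BrCl2C–CCl2Br gives methyl 4-bromo-7-methoxy-2,2-dimethyl-1,3-benzodioxole-5-carboxylate F2. TFA/H2O (9:1, rt) removes the acetonide and delivers 2.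

Step 2 (slow transmetalation at a bromide flanked on both sides, and interference of the free catechol with palladium and tin). The fallback sets out from compound 2 and comes back at compound 4, masking the catechol and using a boron-based hydroxymethyl anion equivalent. Compound 2 is benzylated (BnBr, K2CO3, DMF) to methyl 3,4-bis(benzyloxy)-2-bromo-5-methoxybenzoate F3. Suzuki–Miyaura coupling with potassium (acetoxymethyl)trifluoroborate (Pd(OAc)2, RuPhos, Na2CO3, dioxane/H2O, 100 °C) follows; the acetate is hydrolysed in the flask and acidic work-up closes the lactone, giving 4,5-bis(benzyloxy)-6-methoxyisobenzofuran-1(3H)-one F4. Hydrogenolysis (H2, 1 atm, Pd/C, EtOAc; no alkene is present yet) gives 4.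

Step 6 (4-O- against 5-O-alkylation, bis-alkylation, or SN2' attack in the Mitsunobu reaction). The fallback sets out from compound 10 and comes back at compound 11, replacing redox activation of the alcohol by a weak-base phenoxide alkylation. Compound 10 is converted by the Appel reaction (CBr4, PPh3, CH2Cl2, 0 °C) into (6E,10E)-12-bromo-2,6,10-trimethyldodeca-6,10-dien-2-yl acetate F5. Compound 4 is then alkylated with F5 using Li2CO3 (1.1 equiv) in DMF at rt; this base ionizes only the more acidic 5-OH and gives 11.

**Further compounds**
F1 | step 1 | methyl 7-methoxy-2,2-dimethyl-1,3-benzodioxole-5-carboxylate | COC(=O)c1cc(OC)c2OC(C)(C)Oc2c1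
F2 | step 1 | methyl 4-bromo-7-methoxy-2,2-dimethyl-1,3-benzodioxole-5-carboxylate | COC(=O)c1cc(OC)c2OC(C)(C)Oc2c1Br
F3 | step 2 | methyl 3,4-bis(benzyloxy)-2-bromo-5-methoxybenzoate | COC(=O)c1cc(OC)c(OCc2ccccc2)c(OCc2ccccc2)c1Br
F4 | step 2 | 4,5-bis(benzyloxy)-6-methoxyisobenzofuran-1(3H)-one | COc1cc2c(c(OCc3ccccc3)c1OCc1ccccc1)COC2=O
F5 | step 6 | (6E,10E)-12-bromo-2,6,10-trimethyldodeca-6,10-dien-2-yl acetate | BrC/C=C(\C)CC/C=C(\C)CCCC(C)(C)OC(C)=O
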